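## Analysis of the target

The target 16 is a row of three fully substituted phloroglucinol-type benzene rings joined by two methylene bridges. It has no other rings and no stereocentres, and a mirror plane through C1 and C4 of the central ring A makes the two outer rings equivalent. Ring A is a 2,4,6-trihydroxybutyrophenone (butanoyl at C1, hydroxyls at C2, C4 and C6) that carries the bridges at C3 and C5. Each outer ring, numbered from its bridge carbon C1', carries OH at C2', butanoyl at C3', OH at C4', methyl at C5' and methoxy at C6'. Its one methyl ether therefore lies para to that ring's ketone, between the bridge carbon and the C-methyl. The sensitive parts are the electron-rich polyphenol nuclei, which oxidise in basic solution under air, and the aryl–CH2–aryl links, which strong acid can cleave by ipso protonation of a trihydroxyphenyl ring. The difficulty is the substitution pattern: three hexasubstituted rings, nine oxygen functions of which exactly two are methylated, and two unsymmetrical outer rings that must be attached through one particular carbon. The strategy rests on reading each outer ring as an open six-carbon chain C4'–C3'–C2'–C1'–C6'–C5' at the oxidation level of a 3,5-dioxo ester. In that chain C4' is the ester carbon, C3' a methylene, C2' and C6' ketone carbons, C1' the doubly activated carbon that bears the bridge, and C5' the α-carbon of a propanoyl end whose terminal methyl becomes the ring methyl. Closing C5' onto C4' makes the ring, and the point of attachment to ring A is fixed beforehand by enolate alkylation instead of by aromatic substitution on a ring with two free positions.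

## Retrosynthetic reasoning

**Ring-A oxygens (16 ⇒ 15).** The three O–benzyl bonds on ring A are cut last. Ring A must stay masked until the outer rings are complete, for two reasons. A free ring-A phenol next to a bridge would trap the side-chain ketones of the open-chain precursor as cyclic hemiketals, and it would compete in the methylation. Benzyl is chosen because hydrogenolysis removes it without touching aryl methyl ethers, hydrogen-bonded ketones or the bridges.

**Methyl ethers (15 ⇒ 14).** The two O–CH3 bonds at C6' are cut next. The methylation is placed after the outer-ring ketones are in, because only then do the three hydroxyls of an outer ring differ: the one para to the carbonyl is the most acidic and is not chelated.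

**Outer-ring ketones (14 ⇒ 12).** The C3'–acyl bonds are cut. C3' is the only unsubstituted carbon on each outer ring of hexaphenol 12, so the acylation has no regiochemical choice. The forward reaction must be mild enough to spare the benzyl ethers of ring A, which argues for a nitrile-based acylation under hydrogen-halide catalysis and against a strong Lewis acid.

**Outer rings (12 ⇒ 10).** Both outer rings are opened at C4'–C5', giving the bis(diketo ester) 10. This is the central disconnection: it turns two unsymmetrical aromatic rings into two identical open chains. The forward reaction is a two-fold intramolecular Claisen condensation, in which each propanoyl α-carbon must acylate itself with the ester at the other end of its arm and the product must aromatise.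

**Bridges (10 ⇒ 5 + 9).** The bond between each bridge carbon and C1' (C4 of the diketo ester) is cut, giving the bis(chloromethyl) ketone 5 and two molecules of methyl 3,5-dioxoheptanoate 9. C4 of 9 is the most acidic position, so a weak base and a benzylic halide should join the pieces there. The chloride is used in place of a bromide because the usual bromomethylation medium would strip aryl benzyl ethers.

**Diketo ester (9 ⇒ 6 + 7).** The C4–C5 bond of 9 is cut, giving methyl acetoacetate 6 and methyl propanoate 7. The forward reaction is acylation of the acetoacetate dianion 8 at its terminal carbon.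

**Chloromethyl groups (5 ⇒ 4).** The two ring-A C–CH2Cl bonds are cut back to the tribenzyl ether 4. Its two free carbons each lie ortho to two and para to one alkoxy group, so a one-carbon electrophile should enter both.

**Ring-A core (4 ⇒ 3 ⇒ 1 + 2).** The benzyl ethers come off to give the trihydroxy ketone 3, and the ring-A ketone is cut to phloroglucinol 1 and butanoyl chloride 2. The ring-A butanoyl is installed first, when no other group is present to complicate a Friedel–Crafts acylation.

## Alternatives that were turned down

**Alternative 1:** Ring A is cut at C3–C4 and C1–C2 and assembled by a Danheiser benzannulation. The partners are 3-ethoxy-4-[(2,4,6-trimethoxy-3-methylphenyl)methyl]cyclobut-2-en-1-one A1 and the ynol ether 1,3,5-trimethoxy-2-(3-methoxyprop-2-yn-1-yl)-4-methylbenzene A2. On heating, A1 opens to a vinylketene, adds A2 in a [2+2] sense, and the new cyclobutenone opens and electrocyclises to the phenol 3-ethoxy-5-methoxy-2,6-bis[(2,4,6-trimethoxy-3-methylphenyl)methyl]phenol A3.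
- For it: the route is convergent, the substitution pattern of ring A follows from the pericyclic mechanism, the three ring-A oxygens arrive differentiated, and no Lewis acid is needed. On convergence and on certainty of the ring-A pattern it is stronger than the chosen route.
- Against it: A1 and A2 each need a multistep synthesis from a protected methylphloroglucinol unit, and the doubly activated propargylic CH2 of A2 invites isomerisation to an allenyl ether.
- Against it, after the key step: A3 still lacks all three butanoyl groups, which must enter between two alkoxy groups each. Then exactly six O-alkyl groups ortho to the ketones must be removed while the two para methyl ethers stay. Chelation-controlled dealkylation with boron halides takes the first ortho ether of each ketone easily, but the second is slow once the carbonyl is tied up, and the forcing conditions threaten the para ethers and the bridges.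
- Comparison: the chosen route is shorter and never has to cleave an aryl methyl ether, because its outer rings are born as free phenols.

**Alternative 2:** The ring-A ketone and its neighbouring hydroxyl are cut together (C1–carbonyl and C2–O). A fluoride source releases the C1–C2 aryne from 3,5-bis(benzyloxy)-2,4-bis[(2,4,6-trimethoxy-3-methylphenyl)methyl]-6-(trimethylsilyl)phenyl trifluoromethanesulfonate A4. Butanoic acid A5 adds across it: the oxygen adds to C2, and the aryl anion at C1 takes the acyl group. The product is 1-{4,6-bis(benzyloxy)-2-hydroxy-3,5-bis[(2,4,6-trimethoxy-3-methylphenyl)methyl]phenyl}butan-1-one A6.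
- For it: ketone and ortho hydroxyl are installed in one operation under neutral conditions, and the C6 benzyloxy group steers the oxygen nucleophile to the distal aryne carbon, which is the required sense. On mildness of the ring-A acylation it is stronger.
- Against it: A4 is a hexasubstituted ortho-silyl aryl triflate that needs a long linear build-up on a crowded ring. The aryne is flanked on both sides, so addition is slow, and the acid can protonate the aryl anion before the acyl shift, giving an aryl ester instead of the ketone.
- Against it, after the key step: A6 has trimethoxy outer rings, so two hindered acylations and four selective ortho-demethylations remain, as in Alternative 1.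
- Comparison: the mild ketone installation is not needed in the chosen route, because the ring-A ketone is made in step 1 on phloroglucinol itself, where a Friedel–Crafts acylation has nothing to damage.

**Alternative 3:** The three ring-A C–O bonds are cut. Ring A starts as 1,3,5-trifluorobenzene A7, each ring hydrogen of which lies between two fluorines, and is elaborated to 1-{2,4,6-trifluoro-3,5-bis[(2,4,6-trimethoxy-3-methylphenyl)methyl]phenyl}butan-1-one A8. Three-fold substitution of A8 by benzyloxide then gives 1-{2,4,6-tris(benzyloxy)-3,5-bis[(2,4,6-trimethoxy-3-methylphenyl)methyl]phenyl}butan-1-one A9.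
- For it: the metalation sites are unambiguous, the starting material is cheap, all three fluorines are ortho or para to the ketone, and the bond-forming steps are standard. A9 has the same ring-A protection as compound 12. On reliability of the key step it is stronger than the chosen route.
- Against it: the ketone of A8 is enolisable, and benzyloxide will form the enolate, which pushes charge into the ring and shuts down the substitution. Each alkoxy group that enters deactivates further, the last fluorine sits between two benzylic substituents, and a polyfluoroaryl ketone can lose its acyl group to alkoxide.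
- Against it, after the key step: A9 again has trimethoxy outer rings, so two acylations and four selective demethylations remain.
- Comparison: A9 and compound 12 differ only in the state of the outer-ring oxygens. The chosen route accepts a riskier ring-forming step to obtain them free, so that the endgame is one mild acylation and one selective methylation per ring.

Key step: step 6

Remark: compound 10 has two enolisable stereocentres (C4 of each arm). It is taken on as a mixture of diastereomers and tautomers, because both centres become aromatic carbons in step 6.

## Route

Step 1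
Reactants: 1 phloroglucinol (benzene-1,3,5-triol); 2 butanoyl chloride
Product: 3 1-(2,4,6-trihydroxyphenyl)butan-1-one
Conditions: AlCl3 (3.5 equiv), PhNO2, 0 °C to 60 °C; then ice, 1 M HCl
Reagents that add atoms: none
Why: Friedel–Crafts C-acylation of phloroglucinol; every ring carbon is activated, and the first acyl group deactivates the ring by conjugation and chelation, so the mono-ketone should predominate.

Step 2
Reactants: 3 1-(2,4,6-trihydroxyphenyl)butan-1-one
Product: 4 1-[2,4,6-tris(benzyloxy)phenyl]butan-1-one
Conditions: BnBr (3.6 equiv), K2CO3 (4 equiv), Bu4NI (cat.), DMF, 60 °C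
Reagents that add atoms: benzyl bromide, BrCc1ccccc1
Why: Williamson O-benzylation; in a dipolar aprotic solvent the acyl-stabilised phenoxides should react at oxygen in preference to carbon, and warming brings the two chelated hydroxyls to reaction.

Step 3
Reactants: 4 1-[2,4,6-tris(benzyloxy)phenyl]butan-1-one
Product: 5 1-[2,4,6-tris(benzyloxy)-3,5-bis(chloromethyl)phenyl]butan-1-one
Conditions: ClCH2OMe (excess), ZnCl2 (0.2 equiv), CH2Cl2, 0 °C to rt
Reagents that add atoms: chloromethyl methyl ether, COCCl
Why: Blanc chloromethylation; each free carbon of 4 is ortho to two and para to one benzyloxy group and the ketone is twisted out of conjugation, so both should react under a weak Lewis acid that leaves aryl benzyl ethers intact, and in the hexasubstituted product the alkoxy groups are forced out of plane, which should make the benzylic chlorides stable enough to isolate.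

Step 4
Reactants: 6 methyl acetoacetate (methyl 3-oxobutanoate); 7 methyl propanoate
Product: 9 methyl 3,5-dioxoheptanoate, via methyl acetoacetate dianion 8 (not isolated)
Conditions: NaH (1 equiv), THF, 0 °C; n-BuLi (1 equiv), 0 °C; 7 (0.5 equiv), 0 °C to rt; then 1 M HCl
Reagents that add atoms: none
Why: Claisen-type acylation of the β-keto ester dianion at its terminal, most nucleophilic carbon; the ester is limiting because the more acidic diketo ester product is deprotonated by a second equivalent of dianion.

Step 5
Reactants: 5 1-[2,4,6-tris(benzyloxy)-3,5-bis(chloromethyl)phenyl]butan-1-one; 9 methyl 3,5-dioxoheptanoate (4 equiv)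
Product: 10 dimethyl 4,4'-{[2,4,6-tris(benzyloxy)-5-butanoyl-1,3-phenylene]bis(methylene)}bis(3,5-dioxoheptanoate)
Conditions: K2CO3 (4 equiv), NaI (0.2 equiv), acetone, 50 °C
Reagents that add atoms: none
Why: C-alkylation of a β-diketone monoanion by a benzylic halide (SN2 with in situ Finkelstein exchange); carbonate removes only the most acidic proton, at C4 between the two ketones, benzylic halides favour carbon over oxygen, and excess 9 together with the bulk of the new substituent should suppress a second alkylation; the two C4 centres form without control and are erased in step 6.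

Step 6
Reactants: 10 dimethyl 4,4'-{[2,4,6-tris(benzyloxy)-5-butanoyl-1,3-phenylene]bis(methylene)}bis(3,5-dioxoheptanoate)
Product: 12 1-{2,4,6-tris(benzyloxy)-3,5-bis[(2,4,6-trihydroxy-3-methylphenyl)methyl]phenyl}butan-1-one, via bis-cyclohexanetrione 11 (not isolated)
Conditions: NaOMe (12 equiv), MeOH, reflux, Ar; then cold 1 M HCl
Reagents that add atoms: none
Why: Methoxide deprotonates each arm reversibly at C2, C4 and C6; the dominant anions, enolised at C2 or C4, are unproductive but exchange protons with the minor C5–C6 enolate, whose carbon C6 (ring atom C5') adds to the un-enolised ester carbonyl C1 (ring atom C4'), and loss of methoxide gives the cyclohexane-1,3,5-trione 11, which enolises at once to the phloroglucinolate. The closest known reaction type is the base-mediated intramolecular Claisen (Dieckmann-type) condensation of 3,5-dioxoalkanoates to cyclohexane-1,3,5-triones and phloroglucinols, the laboratory counterpart of the polyketide route to phloroglucinol. Each of the two rings closes in the 6-(enolendo)-exo-trig mode, which the rules for enolate ring closure allow, and the two closures are independent of each other. No stereocentre is formed, and the two labile C4 centres of 10 disappear on aromatisation. The selectivity required is C-acylation by C6 over O-acylation by the C5 enolate oxygen (a 4-hydroxy-2-pyranone) and over retro-Claisen cleavage of the 2-substituted 1,3-diketone; the pyranone should be reopened by methoxide in methanol, the enolised diketone is shielded from methoxide, and the carbocycle leaves every equilibrium as an aromatic phenolate. Methoxide in methanol is preferred to complete deprotonation with excess LiN(i-Pr)2, because in the resulting trianion the ester is locked as an enolate and is no longer an acylating agent. The ring-A ketone should take no part, since it is flanked by two benzyloxy groups and no arm carbanion can reach it through a ring of workable size.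

Step 7
Reactants: 12 1-{2,4,6-tris(benzyloxy)-3,5-bis[(2,4,6-trihydroxy-3-methylphenyl)methyl]phenyl}butan-1-one
Product: 14 1-{2,4,6-tris(benzyloxy)-3,5-bis[(3-butanoyl-2,4,6-trihydroxy-5-methylphenyl)methyl]phenyl}butan-1-one, via bis-ketiminium dichloride 13 (not isolated)
Conditions: PrCN (6 equiv), ZnCl2 (0.3 equiv), HCl (g), Et2O–dioxane, 0 °C; then H2O, 90 °C
Reagents that add atoms: butanenitrile, CCCC#N; water, O
Why: Houben–Hoesch acylation; the activated nitrile is a weak electrophile that should attack only the one free carbon of each trihydroxyphenyl ring, the ketiminium salt cannot react a second time, and aryl benzyl ethers tolerate ethereal HCl at 0 °C and the short aqueous hydrolysis.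

Step 8
Reactants: 14 1-{2,4,6-tris(benzyloxy)-3,5-bis[(3-butanoyl-2,4,6-trihydroxy-5-methylphenyl)methyl]phenyl}butan-1-one
Product: 15 1-{2,4,6-tris(benzyloxy)-3,5-bis[(3-butanoyl-2,4-dihydroxy-6-methoxy-5-methylphenyl)methyl]phenyl}butan-1-one
Conditions: Me2SO4 (2.1 equiv), K2CO3 (2.2 equiv), acetone, 0 °C to rt
Reagents that add atoms: dimethyl sulfate, COS(=O)(=O)OC
Why: Selective Williamson O-methylation; in a 2,4,6-trihydroxyaryl ketone the hydroxyl para to the carbonyl is the most acidic and is not hydrogen-bonded to it, so one equivalent of weak base and of a hard methylating agent per ring should methylate O6' first, while the ortho hydroxyls are less acidic, one of them is chelated, and no base is left for them.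

Step 9
Reactants: 15 1-{2,4,6-tris(benzyloxy)-3,5-bis[(3-butanoyl-2,4-dihydroxy-6-methoxy-5-methylphenyl)methyl]phenyl}butan-1-one
Product: 16 1-{3,5-bis[(3-butanoyl-2,4-dihydroxy-6-methoxy-5-methylphenyl)methyl]-2,4,6-trihydroxyphenyl}butan-1-one (target)
Conditions: H2 (1 atm), 10% Pd/C, EtOAc–MeOH, rt
Reagents that add atoms: none
Why: Hydrogenolysis of benzyl aryl ethers over palladium; aryl methyl ethers, diarylmethane C–C bonds and hydrogen-bonded aryl ketones should be untouched at room temperature and atmospheric pressure if the reaction is stopped after uptake for three benzyl groups.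

## Compound list

1 | phloroglucinol (benzene-1,3,5-triol) | Oc1cc(O)cc(O)c1 | starting material
2 | butanoyl chloride | CCCC(=O)Cl | starting material
3 | 1-(2,4,6-trihydroxyphenyl)butan-1-one | CCCC(=O)c1c(O)cc(O)cc1O | intermediate
4 | 1-[2,4,6-tris(benzyloxy)phenyl]butan-1-one | CCCC(=O)c1c(OCc2ccccc2)cc(OCc2ccccc2)cc1OCc1ccccc1 | intermediate
5 | 1-[2,4,6-tris(benzyloxy)-3,5-bis(chloromethyl)phenyl]butan-1-one | CCCC(=O)c1c(OCc2ccccc2)c(CCl)c(OCc2ccccc2)c(CCl)c1OCc1ccccc1 | intermediate
6 | methyl acetoacetate (methyl 3-oxobutanoate) | COC(=O)CC(C)=O | starting material
7 | methyl propanoate | CCC(=O)OC | starting material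
8 | methyl acetoacetate dianion, sodium lithium salt | COC(=O)[CH-]C(=O)[CH2-].[Na+].[Li+] | intermediate (not isolated)
9 | methyl 3,5-dioxoheptanoate | CCC(=O)CC(=O)CC(=O)OC | intermediate
10 | dimethyl 4,4'-{[2,4,6-tris(benzyloxy)-5-butanoyl-1,3-phenylene]bis(methylene)}bis(3,5-dioxoheptanoate), mixture of diastereomers | CCCC(=O)c1c(OCc2ccccc2)c(CC(C(=O)CC)C(=O)CC(=O)OC)c(OCc2ccccc2)c(CC(C(=O)CC)C(=O)CC(=O)OC)c1OCc1ccccc1 | intermediate
11 | 2,2'-{[2,4,6-tris(benzyloxy)-5-butanoyl-1,3-phenylene]bis(methylene)}bis(4-methylcyclohexane-1,3,5-trione) | CCCC(=O)c1c(OCc2ccccc2)c(CC2C(=O)CC(=O)C(C)C2=O)c(OCc2ccccc2)c(CC2C(=O)CC(=O)C(C)C2=O)c1OCc1ccccc1 | intermediate (not isolated)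
12 | 1-{2,4,6-tris(benzyloxy)-3,5-bis[(2,4,6-trihydroxy-3-methylphenyl)methyl]phenyl}butan-1-one | CCCC(=O)c1c(OCc2ccccc2)c(Cc2c(O)cc(O)c(C)c2O)c(OCc2ccccc2)c(Cc2c(O)cc(O)c(C)c2O)c1OCc1ccccc1 | intermediate
13 | bis-ketiminium dichloride of 14 (each C3' carries C(=NH2+)CH2CH2CH3, chloride counter-ions) | CCCC(=O)c1c(OCc2ccccc2)c(Cc2c(O)c(C(=[NH2+])CCC)c(O)c(C)c2O)c(OCc2ccccc2)c(Cc2c(O)c(C(=[NH2+])CCC)c(O)c(C)c2O)c1OCc1ccccc1.[Cl-].[Cl-] | intermediate (not isolated)
14 | 1-{2,4,6-tris(benzyloxy)-3,5-bis[(3-butanoyl-2,4,6-trihydroxy-5-methylphenyl)methyl]phenyl}butan-1-one | CCCC(=O)c1c(OCc2ccccc2)c(Cc2c(O)c(C(=O)CCC)c(O)c(C)c2O)c(OCc2ccccc2)c(Cc2c(O)c(C(=O)CCC)c(O)c(C)c2O)c1OCc1ccccc1 | intermediate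
15 | 1-{2,4,6-tris(benzyloxy)-3,5-bis[(3-butanoyl-2,4-dihydroxy-6-methoxy-5-methylphenyl)methyl]phenyl}butan-1-one | CCCC(=O)c1c(OCc2ccccc2)c(Cc2c(O)c(C(=O)CCC)c(O)c(C)c2OC)c(OCc2ccccc2)c(Cc2c(O)c(C(=O)CCC)c(O)c(C)c2OC)c1OCc1ccccc1 | intermediate
16 | 1-{3,5-bis[(3-butanoyl-2,4-dihydroxy-6-methoxy-5-methylphenyl)methyl]-2,4,6-trihydroxyphenyl}butan-1-one | CCCC(=O)c1c(O)c(Cc2c(O)c(C(=O)CCC)c(O)c(C)c2OC)c(O)c(Cc2c(O)c(C(=O)CCC)c(O)c(C)c2OC)c1O | target

## Step count and least certain steps

Total: 9 steps. Longest linear sequence: 8 steps (1 → 3 → 4 → 5 → 10 → 12 → 14 → 15 → 16); step 4 is a one-step side branch.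

**Step 6 (key step).** Retro-Claisen cleavage of the 2-substituted 1,3-diketone by methoxide may outrun ring closure, because the nucleophilic C5–C6 enolate is only a minor member of the anion mixture. O-acylation to the pyranone may also drain material, or only one arm may close. A chelating base such as Mg(OMe)2 would be tried first. The fallback gives up ring construction for a union of preformed rings. It sets out from dichloride 5, which is used to C-benzylate commercial 2-methylbenzene-1,3,5-triol F1 (large excess, as its monosodium salt with NaOH in aqueous dioxane, 0 °C to rt) at one of its two equivalent free carbons, and it returns to the route at 12. The price is the risk of a second alkylation on the same triol and of O-alkylation, which the Claisen route avoids by design.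

**Step 3.** The first-formed benzylic chloride may alkylate a free position of another molecule (diarylmethane formation), the second substitution may stall, or benzyl ethers may be lost to the acid generated. The fallback sets out from 4: two-fold Rieche formylation (Cl2CHOMe, AgOTf, CH2Cl2, −78 °C to 0 °C, which spares aryl benzyl ethers) to 2,4,6-tris(benzyloxy)-5-butanoylbenzene-1,3-dicarbaldehyde F2, reduction of the aldehydes only (NaBH4, MeOH–THF, −20 °C) to 1-[2,4,6-tris(benzyloxy)-3,5-bis(hydroxymethyl)phenyl]butan-1-one F3, and chlorination (SOCl2, CH2Cl2, 0 °C) back to 5.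

**Step 5.** The diketonate may alkylate at oxygen or, after proton transfer, at C2, or alkylate twice. The fallback sets out from 5, which alkylates the dianion 8 (generated as in step 4, THF, 0 °C) at its terminal carbon to give dimethyl 5,5'-[2,4,6-tris(benzyloxy)-5-butanoyl-1,3-phenylene]bis(3-oxopentanoate) F4. The dianions of both β-keto ester arms of F4 (excess LiN(i-Pr)2, THF, −78 °C to 0 °C) are then acylated at the γ-carbon with methyl propanoate 7, returning to the route at 10. Here the regiochemistry of both C–C bonds follows from dianion reactivity.

**Step 7.** Acid may shift or remove benzyl groups, or cleave a bridge by ipso protonation of a trihydroxyphenyl ring, and the second ring may acylate incompletely. The fallback acylates before the rings are joined. Houben–Hoesch reaction of F1 with butanenitrile (ZnCl2, HCl, Et2O, 0 °C; then hot water) gives 1-(2,4,6-trihydroxy-3-methylphenyl)butan-1-one F5, which has a single free ring carbon. C-benzylation of excess F5 (NaOH, aqueous dioxane, 0 °C to rt) by dichloride 5 then returns to the route at 14.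

**Step 8.** Methylation may fail to distinguish the para hydroxyl from the unchelated ortho hydroxyl, may run on to dimethyl ethers, or may occur at the methyl-bearing ring carbon with loss of aromaticity. The fallback moves the selectivity problem to a small monomer, where isomers can be separated. F5, prepared from F1 as in the fallback for step 7, is methylated (Me2SO4, K2CO3, acetone) to 1-(2,6-dihydroxy-4-methoxy-3-methylphenyl)butan-1-one F6. C-benzylation of excess F6 at its one free carbon (NaOH, aqueous dioxane) by dichloride 5 returns to the route at 15.

## Further compounds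

F1 | step 6 | 2-methylbenzene-1,3,5-triol | Cc1c(O)cc(O)cc1O
F2 | step 3 | 2,4,6-tris(benzyloxy)-5-butanoylbenzene-1,3-dicarbaldehyde | CCCC(=O)c1c(OCc2ccccc2)c(C=O)c(OCc2ccccc2)c(C=O)c1OCc1ccccc1
F3 | step 3 | 1-[2,4,6-tris(benzyloxy)-3,5-bis(hydroxymethyl)phenyl]butan-1-one | CCCC(=O)c1c(OCc2ccccc2)c(CO)c(OCc2ccccc2)c(CO)c1OCc1ccccc1
F4 | step 5 | dimethyl 5,5'-[2,4,6-tris(benzyloxy)-5-butanoyl-1,3-phenylene]bis(3-oxopentanoate) | CCCC(=O)c1c(OCc2ccccc2)c(CCC(=O)CC(=O)OC)c(OCc2ccccc2)c(CCC(=O)CC(=O)OC)c1OCc1ccccc1
F5 | step 7 | 1-(2,4,6-trihydroxy-3-methylphenyl)butan-1-one | CCCC(=O)c1c(O)cc(O)c(C)c1O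
F6 | step 8 | 1-(2,6-dihydroxy-4-methoxy-3-methylphenyl)butan-1-one | CCCC(=O)c1c(O)cc(OC)c(C)c1O
A1 | alternative 1 | 3-ethoxy-4-[(2,4,6-trimethoxy-3-methylphenyl)methyl]cyclobut-2-en-1-one | CCOC1=CC(=O)C1Cc1c(OC)cc(OC)c(C)c1OC
A2 | alternative 1 | 1,3,5-trimethoxy-2-(3-methoxyprop-2-yn-1-yl)-4-methylbenzene | COC#CCc1c(OC)cc(OC)c(C)c1OC
A3 | alternative 1 | 3-ethoxy-5-methoxy-2,6-bis[(2,4,6-trimethoxy-3-methylphenyl)methyl]phenol | Oc1c(Cc2c(OC)cc(OC)c(C)c2OC)c(OC)cc(OCC)c1Cc1c(OC)cc(OC)c(C)c1OC
A4 | alternative 2 | 3,5-bis(benzyloxy)-2,4-bis[(2,4,6-trimethoxy-3-methylphenyl)methyl]-6-(trimethylsilyl)phenyl trifluoromethanesulfonate | C[Si](C)(C)c1c(OS(=O)(=O)C(F)(F)F)c(Cc2c(OC)cc(OC)c(C)c2OC)c(OCc2ccccc2)c(Cc2c(OC)cc(OC)c(C)c2OC)c1OCc1ccccc1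
A5 | alternative 2 | butanoic acid | CCCC(=O)O
A6 | alternative 2 | 1-{4,6-bis(benzyloxy)-2-hydroxy-3,5-bis[(2,4,6-trimethoxy-3-methylphenyl)methyl]phenyl}butan-1-one | CCCC(=O)c1c(O)c(Cc2c(OC)cc(OC)c(C)c2OC)c(OCc2ccccc2)c(Cc2c(OC)cc(OC)c(C)c2OC)c1OCc1ccccc1
A7 | alternative 3 | 1,3,5-trifluorobenzene | Fc1cc(F)cc(F)c1
A8 | alternative 3 | 1-{2,4,6-trifluoro-3,5-bis[(2,4,6-trimethoxy-3-methylphenyl)methyl]phenyl}butan-1-one | CCCC(=O)c1c(F)c(Cc2c(OC)cc(OC)c(C)c2OC)c(F)c(Cc2c(OC)cc(OC)c(C)c2OC)c1F
A9 | alternative 3 | 1-{2,4,6-tris(benzyloxy)-3,5-bis[(2,4,6-trimethoxy-3-methylphenyl)methyl]phenyl}butan-1-one | CCCC(=O)c1c(OCc2ccccc2)c(Cc2c(OC)cc(OC)c(C)c2OC)c(OCc2ccccc2)c(Cc2c(OC)cc(OC)c(C)c2OC)c1OCc1ccccc1
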